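**Strategy.** Each drimane unit is disconnected in ring B at C8–C9. The key step, a titanocene-mediated reductive opening of a terminal epoxide followed by 6-exo-dig radical cyclisation onto an alkyne, forms that bond and at once delivers the exocyclic C8=C12 methylene, the C9 stereocentre and the free C11 hydroxyl: it exploits the homoallylic alcohol array C12=C8–C9–C11–O of ring B. Its precursor is an 8,9-seco ring-A cyclohexane obtained by excising the aromatic ring of dehydroabietic acid, which supplies C4, C5 and C10. One monomer alcohol is then converted by two auxiliary-controlled alkylations into isocitrate ethers, which two esterifications join to the trimer.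

Key step: step 9

Remark: drimane numbering is used throughout (ring A = C1–C5 and C10; ring B = C5–C10; C11 = CH2O on C9; C12 = exocyclic CH2 on C8; C15 = the 4α-CH2O carbon, formerly C18 of dehydroabietic acid). C1' and C2' are the ether-bearing carbon and its neighbour in each isocitrate. D = 15-(tert-butyldimethylsilyloxy)drim-8(12)-en-11-yl. Unit A carries the free central acid, unit C the free 15-OH, unit B lies between.
Assumption: (+)-dehydroabietic acid and all reagents named are taken as commercially available.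

Step 1
Reactants: 1 (+)-dehydroabietic acid
Product: 2 dehydroabietinol
Conditions: LiAlH4, THF, 0 °C to reflux
Reagents that add atoms: none
Why: LiAlH4 reduction of the hindered tertiary acid gives the neopentyl alcohol and leaves the arene and the C4, C5 and C10 stereocentres untouched.

Step 2
Reactants: 2 dehydroabietinol
Product: 3 18-O-TBS-dehydroabietinol
Conditions: TBSCl, imidazole, DMF, rt
Reagents that add atoms: tert-butyldimethylsilyl chloride CC(C)(C)[Si](C)(C)Cl
Why: Silyl ether formation masks the future 15-OH with a group that should survive ozone, hydride, ylide, radical and enolate chemistry.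

Step 3
Reactants: 3 18-O-TBS-dehydroabietinol
Product: 4 8,9-seco diacid
Conditions: O3 (excess), CH2Cl2/MeOH, −20 °C; then H2O2, aq. NaOH, 0 °C to rt; then H3O+ (pH 3)
Reagents that add atoms: ozone [O-][O+]=O; hydrogen peroxide OO
Why: Exhaustive ozonolysis of the electron-rich trialkylbenzene with oxidative work-up (arene as a latent 1,2-dicarboxylic acid) removes C11–C14 and the isopropyl group, so that the ring-fusion carbons C8 and C9 end as carboxyl groups and ring B is opened at C8–C9 while C4, C5 and C10 are untouched.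

Step 4
Reactants: 4 8,9-seco diacid
Product: 5 seco diol
Conditions: LiAlH4, THF, reflux
Reagents that add atoms: none
Why: LiAlH4 reduces both the unhindered and the hindered tertiary carboxylic acid to primary alcohols without affecting the silyl ether.

Step 5
Reactants: 5 seco diol
Product: 6 seco hydroxy aldehyde
Conditions: TEMPO (cat.), PhI(OAc)2, CH2Cl2, 0 °C to rt
Reagents that add atoms: none
Why: The sterically discriminating oxoammonium (TEMPO) oxidation should convert the unhindered C8 carbinol into the aldehyde while the neopentyl C9 carbinol on quaternary C10 survives.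

Step 6
Reactants: 6 seco hydroxy aldehyde
Product: 7 seco alkynol
Conditions: dimethyl (1-diazo-2-oxopropyl)phosphonate, K2CO3, MeOH, rt
Reagents that add atoms: dimethyl (1-diazo-2-oxopropyl)phosphonate CC(=O)C(=[N+]=[N-])P(=O)(OC)OC
Why: Seyferth–Gilbert homologation with the Ohira–Bestmann reagent converts the aldehyde into the terminal alkyne (adds C12) under mild carbonate conditions that tolerate the free neopentyl alcohol.

Step 7
Reactants: 7 seco alkynol
Product: 8 seco alkynal
Conditions: Dess–Martin periodinane, NaHCO3, CH2Cl2, rt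
Reagents that add atoms: none
Why: Dess–Martin oxidation of the neopentyl alcohol gives a non-enolisable aldehyde, so no stereocentre is at risk.

Step 8
Reactants: 8 seco alkynal
Product: 9 seco epoxy-alkyne (both epimers at the oxirane carbon)
Conditions: Me3S+ I−, KN(SiMe3)2, THF, 0 °C
Reagents that add atoms: trimethylsulfonium iodide C[S+](C)C.[I-]
Why: Corey–Chaykovsky epoxidation adds C11 to the hindered aldehyde, and the configuration of the new oxirane carbon is irrelevant because that carbon becomes a planar radical in step 9.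

Step 9
Reactants: 9 seco epoxy-alkyne
Product: 12 15-(TBS-oxy)drim-8(12)-en-11-ol, via β-titanoxy C9 radical 10 (not isolated), via chlorotitanocene alkoxide 11 (not isolated)
Conditions: Cp2TiCl2 (0.2 equiv), Mn dust, 2,4,6-collidine hydrochloride, THF, rt, slow addition of 9
Reagents that add atoms: none
Why: Cp2TiCl (trivalent titanium, formed in situ from Cp2TiCl2 and Mn) transfers one electron to the epoxide, whose C9–O bond breaks to give the secondary β-titanoxy radical 10 (reductive epoxide opening of the Nugent–RajanBabu type) rather than the primary C11 radical. Radical 10 adds to the terminal alkyne in a 6-exo-dig closure of ring B that forms the C8–C9 bond (the 7-endo mode is disfavoured); the exocyclic vinyl radical is quenched by hydrogen abstraction from THF or by reduction and protonation, and collidinium chloride releases 12 from alkoxide 11 and returns titanium to the cycle. The closest known reaction type is the titanocene-mediated radical cyclisation of epoxy-alkynes to 2-methylenecycloalkylmethanols. The new C9 stereocentre is set in a chair-like transition state on the preformed ring A: the tether on C5 and the radical carbon on C10 are trans-diequatorial, which enforces the trans-decalin, and the CH2O–Ti group sits pseudo-equatorial, which should give 9α-H and 9β-CH2O. The step needs regioselective opening to the C9 radical, secured by radical stability and by titanium binding the unhindered CH2–O terminus, and cyclisation faster than capture of 10 by a second trivalent titanium (which would deoxygenate to the vinyl compound), secured by the hindered neopentyl-type radical and the low stationary Cp2TiCl concentration of the catalytic protocol.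

Step 10
Reactants: 12 15-(TBS-oxy)drim-8(12)-en-11-ol
Product: 13 D-oxyacetic acid
Conditions: NaH, BrCH2CO2H, THF, 0 °C to reflux; then H3O+
Reagents that add atoms: bromoacetic acid OC(=O)CBr
Why: Williamson etherification in which the sodium alkoxide of the hindered primary alcohol displaces bromide from sodium bromoacetate, an unhindered electrophile that cannot eliminate.

Step 11
Reactants: 13 D-oxyacetic acid
Product: 15 (S)-4-benzyl-3-(D-oxyacetyl)oxazolidin-2-one, via mixed pivalic anhydride 14 (not isolated)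
Conditions: PivCl, Et3N, THF, −20 °C; then (S)-4-benzyl-2-oxazolidinone, n-BuLi, THF, −78 to 0 °C
Reagents that add atoms: (S)-4-benzyl-2-oxazolidinone O=C1OC[C@H](Cc2ccccc2)N1; pivaloyl chloride CC(C)(C)C(Cl)=O (atoms carried only in 14)
Why: N-acylation of the lithiated oxazolidinone by mixed anhydride 14 installs the chiral auxiliary on the glycolate carboxyl.

Step 12
Reactants: 15 (S)-4-benzyl-3-(D-oxyacetyl)oxazolidin-2-one
Product: 16 C1'-alkylated imide (1'R; CH2CO2t-Bu)
Conditions: NaN(SiMe3)2, THF, −78 °C; then BrCH2CO2t-Bu, −78 to −45 °C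
Reagents that add atoms: tert-butyl bromoacetate BrCC(=O)OC(C)(C)C
Why: Evans alkylation of the chelated (Z)-sodium enolate of the α-alkoxy imide, in which the bromoacetate enters on the face opposite the benzyl group and sets C1' as R.

Step 13
Reactants: 16 C1'-alkylated imide
Product: 17 4-tert-butyl 1-methyl (2R)-2-(D-oxy)butanedioate
Conditions: MeMgBr, MeOH, THF, 0 °C
Reagents that add atoms: methanol CO
Why: Transesterification of the imide with methoxymagnesium bromide removes the auxiliary as the methyl ester under weakly basic conditions that spare the tert-butyl ester and should not epimerise C1'.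

Step 14
Reactants: 17 4-tert-butyl 1-methyl (2R)-2-(D-oxy)butanedioate
Product: 18 (3R)-3-(D-oxy)-4-methoxy-4-oxobutanoic acid
Conditions: TMSOTf, 2,6-lutidine, CH2Cl2, 0 °C; then aqueous work-up (pH 4)
Reagents that add atoms: none
Why: Silyl-triflate-mediated cleavage of the tert-butyl ester (loss of isobutene) under buffered aprotic conditions spares the TBS ether, the methyl ester and the exocyclic alkene.

Step 15
Reactants: 18 (3R)-3-(D-oxy)-4-methoxy-4-oxobutanoic acid
Product: 20 succinyl imide (C1' CO2Me; C2'H2–CO-oxazolidinone), via mixed pivalic anhydride 19 (not isolated)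
Conditions: PivCl, Et3N, THF, −20 °C; then (S)-4-benzyl-2-oxazolidinone, n-BuLi, THF, −78 to 0 °C
Reagents that add atoms: (S)-4-benzyl-2-oxazolidinone O=C1OC[C@H](Cc2ccccc2)N1; pivaloyl chloride CC(C)(C)C(Cl)=O (atoms carried only in 19)
Why: A second N-acylation places the auxiliary on the future central carboxyl, so that C2' becomes the α-carbon of an imide enolate.

Step 16
Reactants: 20 succinyl imide
Product: 21 C2'-alkylated imide (1'R,2'S; CH2CO2allyl)
Conditions: NaN(SiMe3)2, THF, −78 °C; then BrCH2CO2CH2CH=CH2, −78 °C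
Reagents that add atoms: allyl bromoacetate BrCC(=O)OCC=C
Why: Evans alkylation in which the base enolises only the imide α-CH2 (more acidic than the ester α-CH at C1') and allyl bromoacetate attacks anti to the benzyl group to set C2' as S, the low temperature holding back β-elimination of the alkoxide.

Step 17
Reactants: 21 C2'-alkylated imide (allyl series)
Product: 22 monomer acid (1'R,2'S; 1'-CO2Me; 2'-CO2H; CH2CO2allyl; 15-OTBS)
Conditions: LiOH, H2O2, THF/H2O, 0 °C; then Na2SO3; then H3O+
Reagents that add atoms: hydrogen peroxide OO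
Why: Lithium hydroperoxide cleaves the exocyclic imide carbonyl selectively (standard auxiliary removal), freeing the central carboxyl while the methyl and allyl esters should survive.

Step 18
Reactants: 20 succinyl imide
Product: 23 C2'-alkylated imide (1'R,2'S; CH2CO2Me)
Conditions: NaN(SiMe3)2, THF, −78 °C; then BrCH2CO2Me, −78 °C
Reagents that add atoms: methyl bromoacetate BrCC(=O)OC
Why: The same Evans alkylation as in step 16, with methyl bromoacetate, sets C2' as S under control of the benzyl group of the auxiliary.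

Step 19
Reactants: 23 C2'-alkylated imide (methyl series)
Product: 24 unit-A acid (1'-CO2Me; 2'-CO2H; CH2CO2Me; 15-OTBS)
Conditions: LiOH, H2O2, THF/H2O, 0 °C; then Na2SO3; then H3O+
Reagents that add atoms: hydrogen peroxide OO
Why: Lithium hydroperoxide removes the auxiliary at the exocyclic carbonyl as in step 17 without touching the two methyl esters.

Step 20
Reactants: 24 unit-A acid
Product: 25 unit-A allyl ester (2'-CO2allyl; 15-OTBS)
Conditions: allyl bromide, KHCO3, DMF, rt
Reagents that add atoms: allyl bromide C=CCBr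
Why: O-alkylation of the carboxylate under weakly basic conditions protects the central acid as an allyl ester without enolising the β-alkoxy ester.

Step 21
Reactants: 25 unit-A allyl ester
Product: 26 unit-A alcohol (15-OH free)
Conditions: HF·pyridine, pyridine, THF, 0 °C to rt
Reagents that add atoms: none
Why: Buffered fluoride desilylation frees the neopentyl 15-OH while methyl esters, the allyl ester and the exocyclic alkene are inert.

Step 22
Reactants: 22 monomer acid; 26 unit-A alcohol
Product: 28 dimer B–A (15-OTBS on unit B), via Yamaguchi mixed anhydride 27 (not isolated)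
Conditions: 2,4,6-trichlorobenzoyl chloride, Et3N, THF, rt; then 26, DMAP, toluene, rt
Reagents that add atoms: 2,4,6-trichlorobenzoyl chloride O=C(Cl)c1c(Cl)cc(Cl)cc1Cl (atoms carried only in 27)
Why: Yamaguchi esterification in which mixed anhydride 27 acylates the neopentyl 15-OH of 26; no stereocentre is formed and the mild base load should avoid epimerisation at C2'.

Step 23
Reactants: 28 dimer B–A
Product: 29 dimer alcohol (15-OH of unit B free)
Conditions: HF·pyridine, pyridine, THF, 0 °C to rt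
Reagents that add atoms: none
Why: Fluoride desilylation as in step 21 leaves all esters and alkenes intact.

Step 24
Reactants: 22 monomer acid; 29 dimer alcohol
Product: 31 trimer C–B–A (15-OTBS on unit C; three allyl esters), via 2-methyl-6-nitrobenzoic mixed anhydride 30 (not isolated)
Conditions: 2-methyl-6-nitrobenzoic anhydride, Et3N, DMAP (cat.), CH2Cl2, rt
Reagents that add atoms: 2-methyl-6-nitrobenzoic anhydride Cc1cccc([N+](=O)[O-])c1C(=O)OC(=O)c1c(C)cccc1[N+](=O)[O-] (atoms carried only in 30)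
Why: Shiina esterification, in which the aromatic anhydride converts 22 in the flask into mixed anhydride 30 and DMAP transfers only its unhindered aliphatic acyl group to the 15-OH of unit B; the one-pot protocol works with near-equimolar partners under a low base load, which suits the advanced alcohol 29, and no stereocentre is formed.

Step 25
Reactants: 31 trimer C–B–A
Product: 32 trimer alcohol (15-OH of unit C free; three allyl esters)
Conditions: HF·pyridine, pyridine, THF, 0 °C to rt
Reagents that add atoms: none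
Why: Fluoride desilylation frees the last 15-OH under conditions that the ester linkages tolerate.

Step 26
Reactants: 32 trimer alcohol
Product: 33 target
Conditions: Pd(PPh3)4 (cat.), morpholine, THF, rt; then dilute H3O+
Reagents that add atoms: none
Why: Zerovalent-palladium-catalysed allyl transfer to morpholine (Tsuji–Trost deallylation) cleaves the three allyl esters under neutral conditions, leaving methyl esters, inter-unit esters, exocyclic alkenes and all stereocentres untouched.

**Compound list**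

1 | (+)-dehydroabietic acid (abieta-8,11,13-trien-18-oic acid; 4α-CO2H, 4β-Me, 5α-H, 10β-Me) | CC(C)c1ccc2c(c1)CC[C@H]1[C@](C)(C(=O)O)CCC[C@]21C | starting material
2 | dehydroabietinol (abieta-8,11,13-trien-18-ol) | CC(C)c1ccc2c(c1)CC[C@H]1[C@](C)(CO)CCC[C@]21C | intermediate
3 | 18-O-TBS-dehydroabietinol | CC(C)c1ccc2c(c1)CC[C@H]1[C@](C)(CO[Si](C)(C)C(C)(C)C)CCC[C@]21C | intermediate
4 | 8,9-seco diacid: ring A with 4α-CH2OTBS, 4β-Me, 10β-Me, 5α-H; C5–CH2CH2CO2H; C10–CO2H | OC(=O)CC[C@H]1[C@](C)(CO[Si](C)(C)C(C)(C)C)CCC[C@]1(C)C(=O)O | intermediate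
5 | seco diol: C5–(CH2)3OH; C10–CH2OH | OCCC[C@H]1[C@](C)(CO[Si](C)(C)C(C)(C)C)CCC[C@]1(C)CO | intermediate
6 | seco hydroxy aldehyde: C5–CH2CH2CHO; C10–CH2OH | O=CCC[C@H]1[C@](C)(CO[Si](C)(C)C(C)(C)C)CCC[C@]1(C)CO | intermediate
7 | seco alkynol: C5–but-3-ynyl; C10–CH2OH | C#CCC[C@H]1[C@](C)(CO[Si](C)(C)C(C)(C)C)CCC[C@]1(C)CO | intermediate
8 | seco alkynal: C5–but-3-ynyl; C10–CHO | C#CCC[C@H]1[C@](C)(CO[Si](C)(C)C(C)(C)C)CCC[C@]1(C)C=O | intermediate
9 | seco epoxy-alkyne: C5–but-3-ynyl; C10–oxiranyl (both epimers at the oxirane carbon) | C#CCC[C@H]1[C@](C)(CO[Si](C)(C)C(C)(C)C)CCC[C@]1(C)C2CO2 | intermediate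
10 | β-titanoxy C9 radical (Cp2Ti(Cl)O–CH2–CH• on C10) | C#CCC[C@H]1[C@](C)(CO[Si](C)(C)C(C)(C)C)CCC[C@]1(C)[CH]CO[Ti](Cl)(C1C=CC=C1)C1C=CC=C1 | intermediate (not isolated)
11 | chlorotitanocene alkoxide of 12 (tetravalent titanium) | C=C1CC[C@H]2[C@](C)(CO[Si](C)(C)C(C)(C)C)CCC[C@]2(C)[C@H]1CO[Ti](Cl)(C1C=CC=C1)C1C=CC=C1 | intermediate (not isolated)
12 | 15-(TBS-oxy)drim-8(12)-en-11-ol (4α-CH2OTBS, 5α-H, 9α-H, 10β-Me) | C=C1CC[C@H]2[C@](C)(CO[Si](C)(C)C(C)(C)C)CCC[C@]2(C)[C@H]1CO | intermediate
13 | D-oxyacetic acid | C=C1CC[C@H]2[C@](C)(CO[Si](C)(C)C(C)(C)C)CCC[C@]2(C)[C@H]1COCC(=O)O | intermediate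
14 | mixed pivalic anhydride of 13 | C=C1CC[C@H]2[C@](C)(CO[Si](C)(C)C(C)(C)C)CCC[C@]2(C)[C@H]1COCC(=O)OC(=O)C(C)(C)C | intermediate (not isolated)
15 | (S)-4-benzyl-3-(D-oxyacetyl)oxazolidin-2-one | C=C1CC[C@H]2[C@](C)(CO[Si](C)(C)C(C)(C)C)CCC[C@]2(C)[C@H]1COCC(=O)N1[C@@H](Cc2ccccc2)COC1=O | intermediate
16 | (S)-4-benzyl-3-[(2R)-2-(D-oxy)-4-tert-butoxy-4-oxobutanoyl]oxazolidin-2-one | C=C1CC[C@H]2[C@](C)(CO[Si](C)(C)C(C)(C)C)CCC[C@]2(C)[C@H]1CO[C@@H](C(=O)N1[C@@H](Cc2ccccc2)COC1=O)CC(=O)OC(C)(C)C | intermediate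
17 | 4-tert-butyl 1-methyl (2R)-2-(D-oxy)butanedioate | C=C1CC[C@H]2[C@](C)(CO[Si](C)(C)C(C)(C)C)CCC[C@]2(C)[C@H]1CO[C@@H](C(=O)OC)CC(=O)OC(C)(C)C | intermediate
18 | (3R)-3-(D-oxy)-4-methoxy-4-oxobutanoic acid | C=C1CC[C@H]2[C@](C)(CO[Si](C)(C)C(C)(C)C)CCC[C@]2(C)[C@H]1CO[C@@H](C(=O)OC)CC(=O)O | intermediate
19 | mixed pivalic anhydride of 18 | C=C1CC[C@H]2[C@](C)(CO[Si](C)(C)C(C)(C)C)CCC[C@]2(C)[C@H]1CO[C@@H](C(=O)OC)CC(=O)OC(=O)C(C)(C)C | intermediate (not isolated)
20 | methyl (2R)-2-(D-oxy)-4-[(S)-4-benzyl-2-oxooxazolidin-3-yl]-4-oxobutanoate | C=C1CC[C@H]2[C@](C)(CO[Si](C)(C)C(C)(C)C)CCC[C@]2(C)[C@H]1CO[C@@H](C(=O)OC)CC(=O)N1[C@@H](Cc2ccccc2)COC1=O | intermediate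
21 | imide D–O–C1'H(CO2Me)–C2'H(CO-oxazolidinone)–CH2CO2allyl, (1'R,2'S), (S)-benzyl auxiliary | C=C1CC[C@H]2[C@](C)(CO[Si](C)(C)C(C)(C)C)CCC[C@]2(C)[C@H]1CO[C@@H](C(=O)OC)[C@H](CC(=O)OCC=C)C(=O)N1[C@@H](Cc2ccccc2)COC1=O | intermediate
22 | monomer acid D–O–C1'H(CO2Me)–C2'H(CO2H)–CH2CO2allyl, (1'R,2'S) | C=C1CC[C@H]2[C@](C)(CO[Si](C)(C)C(C)(C)C)CCC[C@]2(C)[C@H]1CO[C@@H](C(=O)OC)[C@H](CC(=O)OCC=C)C(=O)O | intermediate
23 | imide D–O–C1'H(CO2Me)–C2'H(CO-oxazolidinone)–CH2CO2Me, (1'R,2'S) | C=C1CC[C@H]2[C@](C)(CO[Si](C)(C)C(C)(C)C)CCC[C@]2(C)[C@H]1CO[C@@H](C(=O)OC)[C@H](CC(=O)OC)C(=O)N1[C@@H](Cc2ccccc2)COC1=O | intermediate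
24 | unit-A acid D–O–C1'H(CO2Me)–C2'H(CO2H)–CH2CO2Me, (1'R,2'S) | C=C1CC[C@H]2[C@](C)(CO[Si](C)(C)C(C)(C)C)CCC[C@]2(C)[C@H]1CO[C@@H](C(=O)OC)[C@H](CC(=O)OC)C(=O)O | intermediate
25 | unit-A allyl ester D–O–C1'H(CO2Me)–C2'H(CO2allyl)–CH2CO2Me | C=C1CC[C@H]2[C@](C)(CO[Si](C)(C)C(C)(C)C)CCC[C@]2(C)[C@H]1CO[C@@H](C(=O)OC)[C@H](CC(=O)OC)C(=O)OCC=C | intermediate
26 | unit-A alcohol: 25 with free 15-OH | C=C1CC[C@H]2[C@](C)(CO)CCC[C@]2(C)[C@H]1CO[C@@H](C(=O)OC)[C@H](CC(=O)OC)C(=O)OCC=C | intermediate
27 | 2,4,6-trichlorobenzoic mixed anhydride of 22 | C=C1CC[C@H]2[C@](C)(CO[Si](C)(C)C(C)(C)C)CCC[C@]2(C)[C@H]1CO[C@@H](C(=O)OC)[C@H](CC(=O)OCC=C)C(=O)OC(=O)c1c(Cl)cc(Cl)cc1Cl | intermediate (not isolated)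
28 | dimer B–A: central carboxyl of unit B esterified with 15-O of unit A; 15-OTBS on unit B; two allyl esters | C=C1CC[C@H]2[C@](C)(COC(=O)[C@@H](CC(=O)OCC=C)[C@@H](OC[C@H]3C(=C)CC[C@H]4[C@](C)(CO[Si](C)(C)C(C)(C)C)CCC[C@]34C)C(=O)OC)CCC[C@]2(C)[C@H]1CO[C@@H](C(=O)OC)[C@H](CC(=O)OC)C(=O)OCC=C | intermediate
29 | dimer alcohol: 28 with free 15-OH on unit B | C=C1CC[C@H]2[C@](C)(COC(=O)[C@@H](CC(=O)OCC=C)[C@@H](OC[C@H]3C(=C)CC[C@H]4[C@](C)(CO)CCC[C@]34C)C(=O)OC)CCC[C@]2(C)[C@H]1CO[C@@H](C(=O)OC)[C@H](CC(=O)OC)C(=O)OCC=C | intermediate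
30 | 2-methyl-6-nitrobenzoic mixed anhydride of 22 | C=C1CC[C@H]2[C@](C)(CO[Si](C)(C)C(C)(C)C)CCC[C@]2(C)[C@H]1CO[C@@H](C(=O)OC)[C@H](CC(=O)OCC=C)C(=O)OC(=O)c1c(C)cccc1[N+](=O)[O-] | intermediate (not isolated)
31 | trimer C–B–A: 15-OTBS on unit C; three allyl esters | C=C1CC[C@H]2[C@](C)(COC(=O)[C@@H](CC(=O)OCC=C)[C@@H](OC[C@H]3C(=C)CC[C@H]4[C@](C)(COC(=O)[C@@H](CC(=O)OCC=C)[C@@H](OC[C@H]5C(=C)CC[C@H]6[C@](C)(CO[Si](C)(C)C(C)(C)C)CCC[C@]56C)C(=O)OC)CCC[C@]34C)C(=O)OC)CCC[C@]2(C)[C@H]1CO[C@@H](C(=O)OC)[C@H](CC(=O)OC)C(=O)OCC=C | intermediate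
32 | trimer alcohol: 31 with free 15-OH on unit C | C=C1CC[C@H]2[C@](C)(COC(=O)[C@@H](CC(=O)OCC=C)[C@@H](OC[C@H]3C(=C)CC[C@H]4[C@](C)(COC(=O)[C@@H](CC(=O)OCC=C)[C@@H](OC[C@H]5C(=C)CC[C@H]6[C@](C)(CO)CCC[C@]56C)C(=O)OC)CCC[C@]34C)C(=O)OC)CCC[C@]2(C)[C@H]1CO[C@@H](C(=O)OC)[C@H](CC(=O)OC)C(=O)OCC=C | intermediate
33 | target | C=C1CC[C@H]2[C@](C)(COC(=O)[C@@H](CC(=O)O)[C@@H](OC[C@H]3C(=C)CC[C@H]4[C@](C)(COC(=O)[C@@H](CC(=O)O)[C@@H](OC[C@H]5C(=C)CC[C@H]6[C@](C)(CO)CCC[C@]56C)C(=O)OC)CCC[C@]34C)C(=O)OC)CCC[C@]2(C)[C@H]1CO[C@@H](C(=O)OC)[C@H](CC(=O)OC)C(=O)O | target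

**Step count.** Total: 26 steps. Longest linear sequence: 24 steps (steps 1–15, 18–21, 22–26).

**Steps most likely to fail**

1. Step 9 (key step). The C9 radical may be reduced by a second trivalent titanium before it cyclises, which deoxygenates the substrate; the 6-exo-dig closure may be slow; or the facial control at C9 may be poor. Fallback: starting from aldehyde 8, Wittig methylenation (Ph3P=CH2, THF) should give the 1,7-enyne F1. Palladium-catalysed borylative enyne cyclisation (Pd(OAc)2 cat., bis(pinacolato)diboron, MeOH, toluene, 50 °C) then closes ring B by the same C8–C9 bond and should give the homoallylic pinacol boronate F2. Oxidation (NaBO3·4H2O, THF/H2O) returns to the route at 12.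

2. Step 3. The arene degradation may stop short or lose selectivity through competing oxidation at benzylic C7 or loss of the silyl ether on prolonged exposure. Fallback: starting from 3, Birch reduction (Li, NH3, t-BuOH, THF, −78 °C) dearomatises ring C to the 8,12-diene F3. Ozonolysis of its two isolated alkenes (O3, CH2Cl2/MeOH, −78 °C), followed by alkaline H2O2 cleavage of the resulting β-dicarbonyl fragments, returns to the route at 4.

3. Step 16 (and its twin, step 18). The imide enolate may expel the drimanyl alkoxide by β-elimination, or facial selectivity may be eroded by the adjacent C1' centre. Fallback: starting from 16, LiOH/H2O2 removes the auxiliary to give the carboxylic acid F4. Its dianion (LiN(i-Pr)2, 2.2 equiv, THF, −78 °C), in which the carboxylate disfavours alkoxide loss and the ether oxygen chelates the ester enolate, is alkylated with allyl bromoacetate anti to the C1' carboxylate (Fráter–Seebach-type control) to give the 2'-tert-butyl ester F5. Methylation with Me3SiCHN2 (MeOH/toluene) gives the triester F6, and TMSOTf/2,6-lutidine cleavage of the tert-butyl ester returns to the route at 22.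

**Further compounds**

F1 | step 9 | seco 1,7-enyne: C5–but-3-ynyl; C10–vinyl | C#CCC[C@H]1[C@](C)(CO[Si](C)(C)C(C)(C)C)CCC[C@]1(C)C=C
F2 | step 9 | 15-(TBS-oxy)drim-8(12)-en-11-yl pinacol boronate | C=C1CC[C@H]2[C@](C)(CO[Si](C)(C)C(C)(C)C)CCC[C@]2(C)[C@H]1CB1OC(C)(C)C(C)(C)O1
F3 | step 3 | 18-O-TBS-abieta-8,12-dien-18-ol | CC(C)C1=CCC2=C(C1)CC[C@H]1[C@](C)(CO[Si](C)(C)C(C)(C)C)CCC[C@]21C
F4 | step 16 | (2R)-2-(D-oxy)-4-tert-butoxy-4-oxobutanoic acid | C=C1CC[C@H]2[C@](C)(CO[Si](C)(C)C(C)(C)C)CCC[C@]2(C)[C@H]1CO[C@@H](C(=O)O)CC(=O)OC(C)(C)C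
F5 | step 16 | D–O–C1'H(CO2H)–C2'H(CO2t-Bu)–CH2CO2allyl, (1'R,2'S) | C=C1CC[C@H]2[C@](C)(CO[Si](C)(C)C(C)(C)C)CCC[C@]2(C)[C@H]1CO[C@@H](C(=O)O)[C@H](CC(=O)OCC=C)C(=O)OC(C)(C)C
F6 | step 16 | D–O–C1'H(CO2Me)–C2'H(CO2t-Bu)–CH2CO2allyl, (1'R,2'S) | C=C1CC[C@H]2[C@](C)(CO[Si](C)(C)C(C)(C)C)CCC[C@]2(C)[C@H]1CO[C@@H](C(=O)OC)[C@H](CC(=O)OCC=C)C(=O)OC(C)(C)C
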